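**Plan**

Numbering follows the heavy atoms of the target SMILES. Ring A = cyclopropane C6–C20–C21, ring B = oxepane C6–C7–O8–C9–C10–C19–C20, ring C = dihydropyran C10–C11–O12–C13–C18–C19, ring D = cycloheptane C18–C19–C20–C21–C22–C23–C24.
Enabling feature: C24 carries O26 and C25 and lies β to C13. With C13 at the lactone level, ring C can hold the Z-enol acetate C18=C24 of a 3-acetyl lactone, an acrylate-type acceptor within reach of a radical at C23, so cutting C23–C24 opens ring D.
Further cuts: C18–C24 and O26–acetyl (acylations); C18–C19 with O12–C13 (hetero-Diels–Alder, ring C); C10=C19 (metathesis) with O8–C9 (etherification, ring B); C6–C21 with C6–C20 (bromomalonate cyclopropanation, ring A); C20=C21 (cross-metathesis).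
Forward order of rings: A, B, C, D, followed by lactone-to-lactol reduction and acetylation.
Stereochemistry: C20 and C21 come from the (S)-prolinol silyl ether catalyst. C6 is fixed because only the hydroxymethyl group cis to C19 can form the cyclic acetal. C19 comes from cycloaddition anti to C21. C24 and C18 are set in the radical step (face control by C19, Z geometry, hydrogen delivery to the open face). C13 comes from anomeric control in the last acetylation.

Key step: step 20

Assumption: the SMILES is taken at face value, which puts C19 and C22 trans on ring A (C7 cis to C19) and makes ring D a trans-fused bicyclo[5.1.0]octane; cyclopropanation of an E-enal delivers exactly this relation.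

**Step 1**
Reactants: 1 but-3-en-1-ol
Product: 2 tert-butyl(but-3-en-1-yloxy)diphenylsilane
Conditions: tBuPh2SiCl, imidazole, CH2Cl2, 0 °C to rt
Reagents that add atoms: tert-butyldiphenylsilyl chloride, CC(C)(C)[Si](Cl)(c1ccccc1)c1ccccc1
Why: Standard silylation of a primary alcohol; this silyl ether is chosen because it must outlast three aqueous-acid steps and several strong bases.

**Step 2**
Reactants: 2 tert-butyl(but-3-en-1-yloxy)diphenylsilane; 3 (E)-crotonaldehyde
Product: 4 (E)-5-(tert-butyldiphenylsilyloxy)pent-2-enal
Conditions: second-generation Hoveyda–Grubbs catalyst (2 mol %), 3 (5 equiv), CH2Cl2, 40 °C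
Reagents that add atoms: none
Why: Olefin cross-metathesis of an unhindered terminal alkene with an excess of the electron-poor partner releases propene and should give the conjugated E-enal under thermodynamic control.

**Step 3**
Reactants: 4 (E)-5-(tert-butyldiphenylsilyloxy)pent-2-enal; 5 diethyl bromomalonate
Product: 6 diethyl (2R,3R)-2-formyl-3-[2-(tert-butyldiphenylsilyloxy)ethyl]cyclopropane-1,1-dicarboxylate (formyl C19 trans to side chain C22)
Conditions: (S)-2-[diphenyl(trimethylsilyloxy)methyl]pyrrolidine (20 mol %), 2,6-lutidine (1.1 equiv), CH2Cl2, 0 °C to rt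
Reagents that add atoms: none
Why: Organocatalytic Michael-initiated ring closure: the malonate carbon (C6) adds to the iminium ion at C21 on the face left open by the diphenyl(silyloxy)methyl group of the (S)-catalyst, and the enamine then displaces bromide, which sets C21 and C20 and places C19 trans to C22.

**Step 4**
Reactants: 6 formyl cyclopropane diester
Product: 7 diethyl (2R,3R)-2-(diethoxymethyl)-3-[2-(tert-butyldiphenylsilyloxy)ethyl]cyclopropane-1,1-dicarboxylate
Conditions: HC(OEt)3, PPTS (cat.), EtOH, rt
Reagents that add atoms: triethyl orthoformate, CCOC(OCC)OCC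
Why: Acid-catalysed acetalisation masks C19 against hydride, and ethoxy groups are used so that any exchange at the ethyl esters is degenerate.

**Step 5**
Reactants: 7 diethyl acetal diester
Product: 9 bicyclic acetal alcohol (3-oxabicyclo[3.1.0]hexane; O links C7 to C19; C5H2OH free; side chain on C21 trans to C19; both C19 anomers), via diol 8 (not isolated)
Conditions: LiAlH4, THF, 0 °C; aqueous work-up; crude 8, PPTS (cat.), CH2Cl2, rt
Reagents that add atoms: none
Why: Hydride reduction of both esters is followed by acid-catalysed transacetalisation in which only the hydroxymethyl group cis to C19 can close the five-membered ring, so C7 (ring oxygen) and C5 (free alcohol) are told apart and C6 becomes a defined stereocentre.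

**Step 6**
Reactants: 9 bicyclic acetal alcohol
Product: 10 4-methoxybenzyl ether of 9 (on O4)
Conditions: NaH, 4-MeOC6H4CH2Cl, Bu4NI (cat.), DMF, 0 °C to rt
Reagents that add atoms: 4-methoxybenzyl chloride, COc1ccc(CCl)cc1
Why: Williamson etherification; a benzyl-type ether is used on O4 because an ester or silyl group could migrate to the neighbouring C7 alkoxide in steps 8 and 9.

**Step 7**
Reactants: 10 bicyclic acetal 4-methoxybenzyl ether
Product: 11 bicyclic lactol (C19 hemiacetal, anomers)
Conditions: 1 M aq HCl, THF, rt
Reagents that add atoms: water, O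
Why: Mild acid hydrolysis of a furanoside-type acetal, to which neither the arylmethyl ether nor the hindered silyl ether responds.

**Step 8**
Reactants: 11 bicyclic lactol
Product: 12 vinylcyclopropane alcohol (vinyl C19 on C20 cis to C7H2OH on C6; C5H2O-arylmethyl and the C22 chain on the other face)
Conditions: Ph3PCH3Br (3 equiv), KOtBu (2.9 equiv), THF, 0 °C to rt
Reagents that add atoms: methyltriphenylphosphonium bromide, C[P+](c1ccccc1)(c1ccccc1)c1ccccc1.[Br-]
Why: Wittig methylenation of the lactol through its open hydroxy aldehyde form; the non-stabilised ylide should react faster than the cyclopropyl C20–H can epimerise.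

**Step 9**
Reactants: 12 vinylcyclopropane alcohol; 13 3-chloro-2-(chloromethyl)prop-1-ene
Product: 14 2-(chloromethyl)allyl ether of 12 (O8–C9 formed)
Conditions: NaH, 13 (5 equiv), Bu4NI (cat.), THF–DMF, 0 °C to rt
Reagents that add atoms: none
Why: Williamson etherification with an allylic chloride that has no β-hydrogen; the excess of 13 suppresses double substitution.

**Step 10**
Reactants: 14 diene ether
Product: 15 bicyclic allylic chloride (3-oxabicyclo[5.1.0]oct-5-ene, rings A and B; C10 bears C11H2Cl)
Conditions: second-generation Grubbs catalyst (5 mol %), CH2Cl2 (5 mM), reflux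
Reagents that add atoms: none
Why: Ring-closing metathesis of the vinyl group with the 1,1-disubstituted alkene; the cis arrangement of both arms on ring A favours the seven-membered ring and loss of ethene drives it.

**Step 11**
Reactants: 15 bicyclic allylic chloride
Product: 16 bicyclic enal (O12=C11H–C10=C19H)
Conditions: N-methylmorpholine N-oxide (5 equiv), NaI (0.2 equiv), MeCN, rt to 50 °C
Reagents that add atoms: N-methylmorpholine N-oxide, C[N+]1([O-])CCOCC1
Why: Amine N-oxide variant of the Kornblum oxidation: SN2 displacement of the iodide-activated allylic chloride by the N-oxide oxygen and base-induced N–O cleavage give the conjugated aldehyde without touching the ethers.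

**Step 12**
Reactants: 16 bicyclic enal; 17 ethyl vinyl ether
Product: 18 tricyclic ethoxy acetal (rings A, B, C; C18 on the face of ring B opposite C21, i.e. cis to H20; C13 anomers)
Conditions: Yb(fod)3 (5 mol %), neat 17, sealed tube, rt to 45 °C
Reagents that add atoms: none
Why: Lanthanide-catalysed inverse-electron-demand hetero-Diels–Alder reaction of the oxadiene O12=C11–C10=C19 with the vinyl ether; the dienophile should reach C19 past H20, on the face of ring B turned away from C21, which sets C19, while the C13 anomers are of no consequence.

**Step 13**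
Reactants: 18 tricyclic ethoxy acetal
Product: 19 tricyclic lactol (C13 hemiacetal, anomers)
Conditions: 0.5 M aq HCl, THF, 0 °C to rt
Reagents that add atoms: water, O
Why: Acid hydrolysis of a 2-alkoxydihydropyran acetal; the product should rest as the cyclic enol-ether lactol, as iridoid lactols do, and is taken on without delay.

**Step 14**
Reactants: 19 tricyclic lactol
Product: 20 tricyclic enol lactone (C13=O, C10=C11)
Conditions: Ag2CO3 on Celite, toluene, reflux
Reagents that add atoms: none
Why: Fétizon oxidation, a neutral heterogeneous method that is selective for lactols and is the usual way from iridoid-type lactols to their enol lactones.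

**Step 15**
Reactants: 20 tricyclic enol lactone
Product: 22 3-acetyl enol lactone (keto and chelated enol forms; C18 not fixed), via lithium enolate 21 (not isolated)
Conditions: LiN(SiMe3)2 (2.2 equiv), THF, −78 °C; 1-acetylimidazole, −78 to −40 °C; aq NH4Cl
Reagents that add atoms: 1-acetylimidazole, CC(=O)n1ccnc1
Why: Claisen-type C-acylation of the lithium lactone enolate; the second equivalent of base removes the acidic C18–H of the product and so prevents proton exchange and double acylation.

**Step 16**
Reactants: 22 3-acetyl enol lactone
Product: 23 hydroxy keto lactone (C5H2OH free)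
Conditions: DDQ (1.3 equiv), CH2Cl2–pH 7 buffer, 0 °C
Reagents that add atoms: none
Why: Oxidative cleavage of the 4-methoxybenzyl ether by hydride abstraction at the electron-rich benzylic position, fast at 0 °C, where dehydrogenation of the keto lactone is not expected.

**Step 17**
Reactants: 23 hydroxy keto lactone
Product: 25 silyl-protected Z-enol acetate (C18=C24 with O26 cis to C13=O; C5H2OAc), via dilithium salt 24 (not isolated)
Conditions: LiN(SiMe3)2 (2.1 equiv), THF, −78 °C; AcCl (3 equiv), −78 to −20 °C
Reagents that add atoms: acetyl chloride, CC(=O)Cl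
Why: O-Acylation of a lithium-chelated β-keto ester enolate: lithium holds O26 and the C13 carbonyl oxygen on the same side of C18=C24, and the hard acyl chloride attacks oxygen because C18 is fully substituted, so the Z-enol acetate should result while the C5 alkoxide is acetylated in the same operation.

**Step 18**
Reactants: 25 silyl-protected Z-enol acetate
Product: 26 Z-enol acetate alcohol (C23H2OH)
Conditions: HF·pyridine, pyridine–THF, 0 °C to rt
Reagents that add atoms: none
Why: Fluoride-induced desilylation under buffered acidic conditions avoids the basic fluoride sources that would cleave the enol esters.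

**Step 19**
Reactants: 26 Z-enol acetate alcohol
Product: 27 tricyclic Z-enol acetate with 2-iodoethyl side chain on C21
Conditions: iodine, PPh3, imidazole, CH2Cl2, 0 °C, dark
Reagents that add atoms: iodine, [I][I]
Why: Appel-type iodination by SN2 displacement of the alkoxyphosphonium ion at the unhindered primary C23.

**Step 20**
Reactants: 27 tricyclic Z-enol acetate iodide
Product: 28 tetracyclic lactone tertiary acetate (rings A–D; H18 cis to H19; O26 cis to C13; C25 cis to H18)
Conditions: (Me3Si)3SiH (1.5 equiv) and 1,1'-azobis(cyclohexanecarbonitrile) (0.3 equiv) in toluene, added by syringe pump over 12 h to 27 (2 mM in degassed toluene), 110 °C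
Reagents that add atoms: none
Why: Proposed new method: the silyl radical abstracts iodine from 27, the nucleophilic primary radical at C23 adds to C24 (the β-carbon of the lactone-conjugated alkene C18=C24, bearing O26 and C25), and the lactone-stabilised C18 radical takes hydrogen from the silane and renews the chain; the closest known reaction type is cyclisation of alkyl radicals onto β-alkoxy- and β-acyloxyacrylates, known in the exo mode at a β-CH, whereas here it must run endo at a fully substituted β-carbon. Ring D closes 7-endo-trig (C18 and C24 both become ring members) and, because C19 and C22 are trans on ring A, as a strained trans-fused bicyclo[5.1.0]octane. C24 is controlled by the C19 stereocentre together with the Z geometry: allylic strain between C25 and C19 holds C20 pseudoaxial, the tether can reach C24 only from the C20 face of ring C, and with O26 cis to C13=O this attack leaves O26 cis to C13 and C25 cis to H18. C18 is controlled by the shape of the new tetracycle: ring D covers the C20 face, so the bulky silane should deliver hydrogen to the open face and give the cis fusion of rings C and D (H18 cis to H19), a centre that base equilibration could also correct. The step needs 7-endo over 6-exo selectivity, secured by the polarity match of the alkyl radical with C24 and by the far greater strain of the trans-bicyclo[4.1.0]heptane that attack at C18 would build, and it needs ring closure to outrun hydrogen transfer, hence the very low stationary silane concentration at high temperature. Ring A should stay intact because C22 separates it from the radical centre (no cyclopropylcarbinyl radical), and the acetate on O4 makes the C5–H bonds poorer partners for a 1,5-hydrogen shift than an ether would.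

**Step 21**
Reactants: 28 tetracyclic lactone tertiary acetate
Product: 29 tetracyclic lactol triol (C13 hemiacetal anomers; C5H2OH; C24–OH)
Conditions: iBu2AlH (7 equiv), CH2Cl2, −78 °C; aq Rochelle salt
Reagents that add atoms: none
Why: Partial reduction of the enol lactone to the lactol at low temperature (the tetrahedral aluminium alkoxide survives until work-up), as practised on iridoid enol lactones, with reductive removal of both acetates in the same operation.

**Step 22**
Reactants: 29 tetracyclic lactol triol
Product: 30 target CNP0250836.2
Conditions: Ac2O, pyridine, 0 °C to rt (no acyl-transfer catalyst)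
Reagents that add atoms: acetic anhydride, CC(=O)OC(C)=O
Why: Acetylation with the unassisted anhydride reaches only the primary and the anomeric hydroxyl groups because the tertiary C24–OH is too hindered, and since the lactol anomers equilibrate the acetate should settle axial (anomeric effect) on the face away from ring D, cis to H18, which sets C13.

**Compound list**

1 | but-3-en-1-ol | C=CCCO | starting material
2 | tert-butyl(but-3-en-1-yloxy)diphenylsilane | C=CCCO[Si](c1ccccc1)(c1ccccc1)C(C)(C)C | intermediate
3 | (E)-crotonaldehyde | C/C=C/C=O | starting material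
4 | (E)-5-(tert-butyldiphenylsilyloxy)pent-2-enal | O=C/C=C/CCO[Si](c1ccccc1)(c1ccccc1)C(C)(C)C | intermediate
5 | diethyl bromomalonate | CCOC(=O)C(Br)C(=O)OCC | starting material
6 | diethyl (2R,3R)-2-formyl-3-[2-(tert-butyldiphenylsilyloxy)ethyl]cyclopropane-1,1-dicarboxylate | O=C[C@@H]1[C@@H](CCO[Si](c2ccccc2)(c2ccccc2)C(C)(C)C)C1(C(=O)OCC)C(=O)OCC | intermediate
7 | diethyl (2R,3R)-2-(diethoxymethyl)-3-[2-(tert-butyldiphenylsilyloxy)ethyl]cyclopropane-1,1-dicarboxylate | CCOC(OCC)[C@@H]1[C@@H](CCO[Si](c2ccccc2)(c2ccccc2)C(C)(C)C)C1(C(=O)OCC)C(=O)OCC | intermediate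
8 | (2R,3R)-1,1-bis(hydroxymethyl) diol from 7 (not isolated) | CCOC(OCC)[C@@H]1[C@@H](CCO[Si](c2ccccc2)(c2ccccc2)C(C)(C)C)C1(CO)CO | intermediate
9 | bicyclic acetal alcohol (4-ethoxy-3-oxabicyclo[3.1.0]hexane, 1-hydroxymethyl, 6-side chain; C19 anomers) | OC[C@@]12COC(OCC)[C@@H]1[C@H]2CCO[Si](c1ccccc1)(c1ccccc1)C(C)(C)C | intermediate
10 | 4-methoxybenzyl ether of 9 | COc1ccc(COC[C@@]23COC(OCC)[C@@H]2[C@H]3CCO[Si](c2ccccc2)(c2ccccc2)C(C)(C)C)cc1 | intermediate
11 | bicyclic lactol (C19 anomers) | COc1ccc(COC[C@@]23COC(O)[C@@H]2[C@H]3CCO[Si](c2ccccc2)(c2ccccc2)C(C)(C)C)cc1 | intermediate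
12 | vinylcyclopropane alcohol (vinyl cis to C7H2OH) | COc1ccc(COC[C@@]2(CO)[C@H](C=C)[C@H]2CCO[Si](c2ccccc2)(c2ccccc2)C(C)(C)C)cc1 | intermediate
13 | 3-chloro-2-(chloromethyl)prop-1-ene | C=C(CCl)CCl | starting material
14 | 2-(chloromethyl)allyl ether of 12 | COc1ccc(COC[C@@]2(COCC(=C)CCl)[C@H](C=C)[C@H]2CCO[Si](c2ccccc2)(c2ccccc2)C(C)(C)C)cc1 | intermediate
15 | bicyclic allylic chloride (3-oxabicyclo[5.1.0]oct-5-ene) | COc1ccc(COC[C@@]23COCC(CCl)=C[C@@H]2[C@H]3CCO[Si](c2ccccc2)(c2ccccc2)C(C)(C)C)cc1 | intermediate
16 | bicyclic enal (3-oxabicyclo[5.1.0]oct-5-ene-5-carbaldehyde) | COc1ccc(COC[C@@]23COCC(C=O)=C[C@@H]2[C@H]3CCO[Si](c2ccccc2)(c2ccccc2)C(C)(C)C)cc1 | intermediate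
17 | ethyl vinyl ether | C=COCC | starting material
18 | tricyclic ethoxy acetal (C13 anomers) | COc1ccc(COC[C@@]23COCC4=COC(OCC)C[C@H]4[C@@H]2[C@H]3CCO[Si](c2ccccc2)(c2ccccc2)C(C)(C)C)cc1 | intermediate
19 | tricyclic lactol (C13 anomers) | COc1ccc(COC[C@@]23COCC4=COC(O)C[C@H]4[C@@H]2[C@H]3CCO[Si](c2ccccc2)(c2ccccc2)C(C)(C)C)cc1 | intermediate
20 | tricyclic enol lactone | COc1ccc(COC[C@@]23COCC4=COC(=O)C[C@H]4[C@@H]2[C@H]3CCO[Si](c2ccccc2)(c2ccccc2)C(C)(C)C)cc1 | intermediate
21 | lithium enolate of 20 (not isolated) | COc1ccc(COC[C@@]23COCC4=COC(O[Li])=C[C@H]4[C@@H]2[C@H]3CCO[Si](c2ccccc2)(c2ccccc2)C(C)(C)C)cc1 | intermediate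
22 | 3-acetyl enol lactone (keto form drawn; C18 not fixed) | COc1ccc(COC[C@@]23COCC4=COC(=O)C(C(C)=O)[C@H]4[C@@H]2[C@H]3CCO[Si](c2ccccc2)(c2ccccc2)C(C)(C)C)cc1 | intermediate
23 | hydroxy keto lactone | OC[C@@]12COCC3=COC(=O)C(C(C)=O)[C@H]3[C@@H]1[C@H]2CCO[Si](c1ccccc1)(c1ccccc1)C(C)(C)C | intermediate
24 | dilithium salt of 23 (C5 alkoxide, chelated Z-enolate; not isolated) | [Li]OC[C@@]12COCC3=COC(=O)/C(=C(/C)O[Li])[C@H]3[C@@H]1[C@H]2CCO[Si](c1ccccc1)(c1ccccc1)C(C)(C)C | intermediate
25 | silyl-protected Z-enol acetate | CC(=O)OC[C@@]12COCC3=COC(=O)/C(=C(/C)OC(C)=O)[C@H]3[C@@H]1[C@H]2CCO[Si](c1ccccc1)(c1ccccc1)C(C)(C)C | intermediate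
26 | Z-enol acetate alcohol | CC(=O)OC[C@@]12COCC3=COC(=O)/C(=C(/C)OC(C)=O)[C@H]3[C@@H]1[C@H]2CCO | intermediate
27 | tricyclic Z-enol acetate iodide (key-step precursor) | CC(=O)OC[C@@]12COCC3=COC(=O)/C(=C(/C)OC(C)=O)[C@H]3[C@@H]1[C@H]2CCI | intermediate
28 | tetracyclic lactone tertiary acetate (key-step product) | CC(=O)OC[C@@]12COCC3=COC(=O)[C@@H]4[C@H]3[C@@H]1[C@H]2CC[C@]4(C)OC(C)=O | intermediate
29 | tetracyclic lactol triol (C13 anomers) | OC[C@@]12COCC3=COC(O)[C@@H]4[C@H]3[C@@H]1[C@H]2CC[C@]4(C)O | intermediate
30 | CNP0250836.2 | CC(=O)OC[C@@]12COCC3=CO[C@H](OC(C)=O)[C@@H]4[C@H]3[C@@H]1[C@H]2CC[C@]4(C)O | target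

**Total step count:** 22. **Longest linear sequence:** 22 steps (1 to 30); 3, 5, 13 and 17 enter as purchased compounds.

**Steps most likely to fail**

**Step 20.** The ring closure is slowed by the fully substituted acceptor carbon and by the strain that builds up in the trans ring fusion. Premature hydrogen transfer from the silane to the C23 radical may therefore win, and a 1,5-hydrogen shift from C5 followed by opening of ring A is a second drain.

**Step 17.** Chelation may be eroded in the dianion, with loss of geometric control, or acylation may occur at C18 instead of O26. The fallback gives up enolate chemistry.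
- It sets out from 23. Ac2O/pyridine at 0 °C acetylates only the primary alcohol to give the acetoxy keto lactone F1.
- Acid-catalysed acyl exchange with isopropenyl acetate (catalytic TsOH, reflux, acetone distilled off) then acts on the neutral enol, whose internal hydrogen bond already holds O26 next to the C13 carbonyl. Under these equilibrating conditions β-keto esters are known to give Z-enol acetates. The route is rejoined at 25.

**Step 12.** The trisubstituted, cyclopropyl-donated oxadiene may react sluggishly, and facial selectivity at C19 may be poor because C5H2OR lies on the face that must be attacked. The fallback replaces the cycloaddition by a stepwise sequence with a far more nucleophilic two-carbon partner.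
- It sets out from 16. Mukaiyama–Michael addition of 1,1-bis(trimethylsilyloxy)ethene (catalytic Me3SiOTf, CH2Cl2, −78 °C), through an open transition state that should respond more strongly to the shielding by C21, gives the aldehyde acid F2 after aqueous work-up.
- Enol lactonisation with Ac2O/NaOAc at 80 °C closes ring C and rejoins the route at 20, so steps 13 and 14 drop out.

**Further compounds**

F1 | step 17 | acetoxy keto lactone | CC(=O)OC[C@@]12COCC3=COC(=O)C(C(C)=O)[C@H]3[C@@H]1[C@H]2CCO[Si](c1ccccc1)(c1ccccc1)C(C)(C)C
F2 | step 12 | aldehyde acid (C10 epimers) | COc1ccc(COC[C@@]23COCC(C=O)[C@@H](CC(=O)O)[C@@H]2[C@H]3CCO[Si](c2ccccc2)(c2ccccc2)C(C)(C)C)cc1
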